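Follow the exchange of E with G in this flask, not its catalyst.

D 0.10 M; X 14 mol%; time 15 d

    G ⇌ D (k1 = 1.14 × 10⁻⁴ min⁻¹)
    E ⇌ G (K2 = 1.9, k2 = 2.25 × 10⁻⁴ min⁻¹)
    D + X ⇌ E + X, rate k3*[D]*[X] forward; the back reaction follows from the equilibrium constant (K3 = 18, k3 = 0.0282 L mol⁻¹ min⁻¹)
    2 X → X2 (k4 = 0.0102 L mol⁻¹ min⁻¹)

- the state of affairs at 15 d: stopped, and by what, or still going (forward and back rates have come level / it is still moving / no working catalyst is left)
- share of the D used up at 15 d
- E at 15 d, in percent of the D charged
- G at 15 d, in percent of the D charged

- a doubled species enters its step squared and goes two at a time
- the reaction counts as stopped when no species that holds the D changes by six tenths of a point or more over the second half of the time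
- run time (flask): 15 d

Climb the time scales from the fastest. G ⇌ D relaxes with a half-life of 0.120 d, both directions together, which is shorter than the 1.2 d forward half-life of D through X, so you should see D pass into G first. At the start D leaves for E through X at 3.95 × 10⁻⁴ min⁻¹ and for G at 0.00390 min⁻¹, which is faster, so I reckon a head start of 9.20% of the D going straight to E.

Next comes E ⇌ G. Adding its forward and back rate constants gives its relaxation constant λ = 3.43 × 10⁻⁴ min⁻¹, a half-life of 1.40 d. That is longer than the first rung, so G and D should hold their ratio while E and G exchange.

X pairs off with a first half-life of 2.43 d, longer again. But G ⇌ D and E ⇌ G already join the three species without X, and λ holds no X.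

By my reckoning the balance stands at E to G to D as 18 to 34.2 to one, so D keeps 1.88%. That gives a conversion of 98.1%, E 33.8% and G 64.3%.

Carry one quantity, 0.0600% here: the open gap, the share of E's distance from balance still unclosed by E ⇌ G at the end of the run, exp(−λt). At half the time it is 2.45%. E closes its distance from the head start, so I reckon the second half moves E by 0.59 percentage points. That sits just under the stopping margin, and the route through X, though slower than λ at the charge, runs beside E ⇌ G, so I commit to rates having come level.

The forecast gives forward and back rates have come level, with conversion 98.1%, E 33.8% and G 64.3%, the run being “over seven time constants”.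

The simulated flask gives forward and back rates have come level, with 98.1% of the D used up, E 33.8% and G 64.3%. In it E moves by 0.59 points between 7.50 d and 15.0 d, against the 0.59 points reckoned. Now take the neighbour flask with 5.6 mol% of X. λ holds no X, so by E ⇌ G the reckoning gives it the same open gap of 0.0600%, on the same balance. That neighbour ends with D 1.88%, E 33.8% and G 64.3%, while 28.8% of its catalyst is still X.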